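**Plan**

- Retrosynthesis: the C2–C3 bond of the furanone is cut first, which leads back to an isomeric cyclic enol carbonate. Next come the two carbonate C–O bonds (CO2 + a 2-butynyl carbinol), the CH2–CH2 bond between the chain and the inner furan, the two bonds at the carbinol carbon (allyl chloride + CO + propynyl), and the furyl–CH2 bond of the difurylmethane.
- Forward: fragment A (the two furans, joined by Negishi coupling) and fragment B (geranyl acetate → E-allylic chloride → skipped ynone → S carbinol) are united by a copper-catalysed Grignard allylic substitution.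
- CO2 then closes a temporary 1,3-dioxolan-2-one ring, and the key step transposes it into the furanone, the last ring formed.
- Enabling feature: in the 4-hydroxyfuran-2(5H)-one ring the lactone carbonyl C2 sits on C3, the carbon end of the enol C3=C4–OH next to the O-bearing C5. The ring is therefore the C-carboxylated form of an acyloin enolate; its O-carboxylated isomer (same atoms, C2 on the C4 oxygen) is a 4-ethylidene-1,3-dioxolan-2-one.
- Stereochemistry: C5 (S) comes from a catalyst-controlled transfer hydrogenation of the ynone, and its C–O and C–H bonds are never broken afterwards. Both E alkenes come from geranyl acetate and an E-selective SeO2 oxidation.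

Key step: step 11

Assumption: CIP analysis of the given SMILES gives S at the ring stereocenter, and alkynyl ketones are taken to follow the aryl-ketone model with the (S,S)-TsDPEN ruthenium catalyst (alkynyl in the place of aryl).

**Route**

Step 1
Reactants: 1 furan-3-ylmethanol
Product: 3 3-(chloromethyl)furan, via furan-3-ylmethyl methanesulfonate 2 (not isolated)
Conditions: MsCl, LiCl, 2,4,6-collidine, DMF, 0 °C
Reagents that add atoms: lithium chloride, [Li+].[Cl-]
Why: Mesylation and in-situ SN2 displacement by chloride under buffered, non-acidic conditions (Meyers-type chlorination) should convert the primary alcohol without harming the acid-labile furan.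

Step 2
Reactants: 3 3-(chloromethyl)furan; 4 methyl 5-bromofuran-3-carboxylate
Product: 6 methyl 5-(furan-3-ylmethyl)furan-3-carboxylate, via (furan-3-ylmethyl)zinc chloride 5 (not isolated)
Conditions: Zn dust, LiCl, THF, 25 °C; then 4, Pd(OAc)2 (2 mol%), SPhos (4 mol%), THF, 25 °C
Reagents that add atoms: none
Why: LiCl-assisted zinc insertion into the heterobenzylic chloride gives an ester-tolerant zinc reagent, and Negishi coupling at the activated 2-bromofuran position should form the difurylmethane with the 2,4-substitution pattern fixed by the bromide.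

Step 3
Reactants: 6 methyl 5-(furan-3-ylmethyl)furan-3-carboxylate
Product: 7 [5-(furan-3-ylmethyl)furan-3-yl]methanol
Conditions: LiAlH4, THF, 0 °C; aqueous work-up
Reagents that add atoms: none
Why: Hydride reduction of the ester to the primary alcohol, to which the furans and the diarylmethane CH2 are inert.

Step 4
Reactants: 7 [5-(furan-3-ylmethyl)furan-3-yl]methanol
Product: 9 4-(chloromethyl)-2-(furan-3-ylmethyl)furan, via [5-(furan-3-ylmethyl)furan-3-yl]methyl methanesulfonate 8 (not isolated)
Conditions: MsCl, LiCl, 2,4,6-collidine, DMF, 0 °C; used without storage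
Reagents that add atoms: lithium chloride, [Li+].[Cl-]
Why: The same mesylate–chloride exchange as in step 1 should give the 3-furylmethyl-type chloride under non-acidic conditions.

Step 5
Reactants: 10 geranyl acetate
Product: 11 (2E,6E)-8-hydroxy-3,7-dimethylocta-2,6-dien-1-yl acetate
Conditions: SeO2 (0.2 equiv), t-BuOOH (3 equiv), salicylic acid (0.1 equiv), CH2Cl2, 25 °C
Reagents that add atoms: tert-butyl hydroperoxide, CC(C)(C)OO
Why: Riley-type allylic oxidation (ene reaction, then [2,3]-sigmatropic shift) should occur at the electron-richer terminal alkene and place the hydroxyl on the E-methyl group, the 2,3-alkene being deactivated by the allylic acetate.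

Step 6
Reactants: 11 (2E,6E)-8-hydroxy-3,7-dimethylocta-2,6-dien-1-yl acetate
Product: 13 (2E,6E)-8-chloro-3,7-dimethylocta-2,6-dien-1-yl acetate, via (2E,6E)-3,7-dimethyl-8-[(methylsulfonyl)oxy]octa-2,6-dien-1-yl acetate 12 (not isolated)
Conditions: MsCl, LiCl, 2,4,6-collidine, DMF, 0 °C
Reagents that add atoms: lithium chloride, [Li+].[Cl-]
Why: Mesylate–chloride exchange at the primary allylic alcohol should proceed by direct SN2 without allylic transposition and leave the acetate untouched.

Step 7
Reactants: 13 (2E,6E)-8-chloro-3,7-dimethylocta-2,6-dien-1-yl acetate; 14 tributyl(prop-1-yn-1-yl)stannane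
Product: 15 (2E,6E)-3,7-dimethyl-9-oxododeca-2,6-dien-10-yn-1-yl acetate
Conditions: CO (5 atm), Pd2(dba)3 (2.5 mol%), PPh3 (10 mol%), THF, 40 °C
Reagents that add atoms: carbon monoxide, [C-]#[O+]
Why: Carbonylative Stille coupling: oxidative addition of the allylic chloride to zerovalent palladium (much faster than ionisation of the allylic acetate), CO insertion at the unsubstituted allyl terminus, propynyl transfer from tin and reductive elimination should give the skipped ynone under neutral conditions that keep the 6E alkene out of conjugation.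

Step 8
Reactants: 15 (2E,6E)-3,7-dimethyl-9-oxododeca-2,6-dien-10-yn-1-yl acetate
Product: 16 (2E,6E,9S)-9-hydroxy-3,7-dimethyldodeca-2,6-dien-10-yn-1-yl acetate
Conditions: Ru[(S,S)-TsNCH(Ph)CH(Ph)NH](p-cymene) (1 mol%), i-PrOH, 25 °C
Reagents that add atoms: none
Why: Noyori asymmetric transfer hydrogenation: in the six-membered hydride/proton transfer transition state the alkynyl group takes the position of aryl, so the (S,S)-catalyst should deliver hydride to the face that gives the 9S carbinol (C5 of the target), and the base-free medium should leave the β,γ-alkene and the acetate alone.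

Step 9
Reactants: 9 4-(chloromethyl)-2-(furan-3-ylmethyl)furan; 16 (2E,6E,9S)-9-hydroxy-3,7-dimethyldodeca-2,6-dien-10-yn-1-yl acetate
Product: 19 (4S,6E,10E)-13-[5-(furan-3-ylmethyl)furan-3-yl]-6,10-dimethyltrideca-6,10-dien-2-yn-4-ol, via {[5-(furan-3-ylmethyl)furan-3-yl]methyl}magnesium chloride 17 (not isolated), via chloromagnesium alkoxide of the hydroxy acetate 18 (not isolated)
Conditions: 9, Mg, THF, 0 °C; 16, MeMgCl (1.0 equiv), THF, −78 °C; 17 (1.5 equiv) added to 18, Li2CuCl4 (5 mol%), THF, −20 → 0 °C; aqueous work-up
Reagents that add atoms: none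
Why: Copper-catalysed Grignard allylic substitution: with the hydroxyl masked as its magnesium alkoxide, the diorganocuprate formed from the heterobenzylic Grignard reagent should displace the primary allylic acetate at the unhindered α-carbon, with retention of the E geometry and faster than addition to the ester carbonyl.

Step 10
Reactants: 19 (4S,6E,10E)-13-[5-(furan-3-ylmethyl)furan-3-yl]-6,10-dimethyltrideca-6,10-dien-2-yn-4-ol
Product: 20 (4Z,5S)-4-ethylidene-5-[(2E,6E)-9-[5-(furan-3-ylmethyl)furan-3-yl]-2,6-dimethylnona-2,6-dien-1-yl]-1,3-dioxolan-2-one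
Conditions: CO2 (1 MPa), AgOAc (10 mol%), DBU (1 equiv), toluene, 25 °C
Reagents that add atoms: carbon dioxide, O=C=O
Why: Silver-catalysed carboxylative cyclisation: the alkyl carbonate formed from the hydroxyl and CO2 should add anti across the silver-activated alkyne in a 5-exo-dig closure, protodemetalation giving the Z-ethylidene carbonate, and since the C–O bond at the stereocenter is not broken the S configuration is retained.

Step 11
Reactants: 20 (4Z,5S)-4-ethylidene-5-[(2E,6E)-9-[5-(furan-3-ylmethyl)furan-3-yl]-2,6-dimethylnona-2,6-dien-1-yl]-1,3-dioxolan-2-one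
Product: 23 (5S)-5-[(2E,6E)-9-[5-(furan-3-ylmethyl)furan-3-yl]-2,6-dimethylnona-2,6-dien-1-yl]-4-hydroxy-3-methylfuran-2(5H)-one, via ring-opened sodium enolate imidazole-1-carboxylate 21 (not isolated), via sodium tetronate 22 (not isolated)
Conditions: sodium imidazol-1-ide (NaC3H3N2, 1.1 equiv), DMF (0.05 M), −40 → 0 °C; then 0.5 M HCl, 0 °C, to pH 3
Reagents that add atoms: none
Why: Proposed new method: imidazolide should add to the carbonate carbonyl of the five-membered enol carbonate, and the tetrahedral intermediate should expel the enol oxygen (the better leaving group), which unmasks the Z sodium enolate C3=C4 regiospecifically while the carbonyl carbon stays tethered through O1 as an imidazole-1-carboxylate (21); C3 then attacks this acyl imidazole, and the expelled imidazolide removes the new C3–H to give tetronate 22 (conjugate base of an acid of pKa about 4), which makes the O→C carboxyl transposition irreversible. The closest known reaction types are the Steglich O→C carboxyl rearrangement of enol carbonates, the cyanide- or DMAP-mediated enol ester to 2-acyl-1,3-dione rearrangement, the ring-opening of 4-alkylidene-1,3-dioxolan-2-ones by O- and N-nucleophiles at the enol C–O side, and the Claisen (Dieckmann-type) closure of O-acylated acyloins and α-acyloxy esters to tetronates. The lactone ring closes in a 5-(enolendo)-exo-trig mode, formally disfavoured for all-carbon chains by Baldwin's enolate rules but the same topology as in Lacey–Dieckmann tetronate closures, where the ring oxygen and the trigonal electrophile make it workable. No stereocenter is formed (C3 ends sp2), and C5 should keep its S configuration because neither its C–O nor its C–H bond is touched: the enolate is made by acyl cleavage, not by deprotonation of an α-oxy ketone. The step needs C- over O-acylation and reaction at C3, not C5; O-attack only regenerates 20 and is reversible while C-attack is drained by tetronate formation, and the enolate position is fixed by the ethylidene group made from the alkyne in step 10.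

**Compound list**

1 | furan-3-ylmethanol | OCc1ccoc1 | starting material
2 | furan-3-ylmethyl methanesulfonate | CS(=O)(=O)OCc1ccoc1 | intermediate
3 | 3-(chloromethyl)furan | ClCc1ccoc1 | intermediate
4 | methyl 5-bromofuran-3-carboxylate | COC(=O)c1coc(Br)c1 | starting material
5 | (furan-3-ylmethyl)zinc chloride | Cl[Zn]Cc1ccoc1 | intermediate
6 | methyl 5-(furan-3-ylmethyl)furan-3-carboxylate | COC(=O)c1coc(Cc2ccoc2)c1 | intermediate
7 | [5-(furan-3-ylmethyl)furan-3-yl]methanol | OCc1coc(Cc2ccoc2)c1 | intermediate
8 | [5-(furan-3-ylmethyl)furan-3-yl]methyl methanesulfonate | CS(=O)(=O)OCc1coc(Cc2ccoc2)c1 | intermediate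
9 | 4-(chloromethyl)-2-(furan-3-ylmethyl)furan | ClCc1coc(Cc2ccoc2)c1 | intermediate
10 | geranyl acetate, (2E)-3,7-dimethylocta-2,6-dien-1-yl acetate | CC(C)=CCC/C(C)=C/COC(C)=O | starting material
11 | (2E,6E)-8-hydroxy-3,7-dimethylocta-2,6-dien-1-yl acetate | OC/C(C)=C/CC/C(C)=C/COC(C)=O | intermediate
12 | (2E,6E)-3,7-dimethyl-8-[(methylsulfonyl)oxy]octa-2,6-dien-1-yl acetate | CS(=O)(=O)OC/C(C)=C/CC/C(C)=C/COC(C)=O | intermediate
13 | (2E,6E)-8-chloro-3,7-dimethylocta-2,6-dien-1-yl acetate | ClC/C(C)=C/CC/C(C)=C/COC(C)=O | intermediate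
14 | tributyl(prop-1-yn-1-yl)stannane | CC#C[Sn](CCCC)(CCCC)CCCC | starting material
15 | (2E,6E)-3,7-dimethyl-9-oxododeca-2,6-dien-10-yn-1-yl acetate | CC#CC(=O)C/C(C)=C/CC/C(C)=C/COC(C)=O | intermediate
16 | (2E,6E,9S)-9-hydroxy-3,7-dimethyldodeca-2,6-dien-10-yn-1-yl acetate | CC#C[C@H](C/C(C)=C/CC/C(C)=C/COC(C)=O)O | intermediate
17 | {[5-(furan-3-ylmethyl)furan-3-yl]methyl}magnesium chloride | Cl[Mg]Cc1coc(Cc2ccoc2)c1 | intermediate
18 | chloromagnesium (2E,6E,9S)-1-acetoxy-3,7-dimethyldodeca-2,6-dien-10-yn-9-olate | CC#C[C@H](C/C(C)=C/CC/C(C)=C/COC(C)=O)O[Mg]Cl | intermediate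
19 | (4S,6E,10E)-13-[5-(furan-3-ylmethyl)furan-3-yl]-6,10-dimethyltrideca-6,10-dien-2-yn-4-ol | CC#C[C@H](C/C(C)=C/CC/C(C)=C/CCc1coc(Cc2ccoc2)c1)O | intermediate
20 | (4Z,5S)-4-ethylidene-5-[(2E,6E)-9-[5-(furan-3-ylmethyl)furan-3-yl]-2,6-dimethylnona-2,6-dien-1-yl]-1,3-dioxolan-2-one | C/C=C1\OC(=O)O[C@H]1C/C(C)=C/CC/C(C)=C/CCc1coc(Cc2ccoc2)c1 | intermediate
21 | sodium (2Z,4S,6E,10E)-13-[5-(furan-3-ylmethyl)furan-3-yl]-4-[(1H-imidazol-1-ylcarbonyl)oxy]-6,10-dimethyltrideca-2,6,10-trien-3-olate | C/C=C(\[O-])[C@H](C/C(C)=C/CC/C(C)=C/CCc1coc(Cc2ccoc2)c1)OC(=O)n1ccnc1.[Na+] | intermediate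
22 | sodium (5S)-5-[(2E,6E)-9-[5-(furan-3-ylmethyl)furan-3-yl]-2,6-dimethylnona-2,6-dien-1-yl]-3-methyl-2-oxo-2,5-dihydrofuran-4-olate | CC1=C([O-])[C@H](C/C(C)=C/CC/C(C)=C/CCc2coc(Cc3ccoc3)c2)OC1=O.[Na+] | intermediate
23 | (5S)-5-[(2E,6E)-9-[5-(furan-3-ylmethyl)furan-3-yl]-2,6-dimethylnona-2,6-dien-1-yl]-4-hydroxy-3-methylfuran-2(5H)-one | CC1=C(O)[C@H](C/C(C)=C/CC/C(C)=C/CCc2coc(Cc3ccoc3)c2)OC1=O | target

**Step count and risks**

Total steps: 11. Longest linear sequence: 7 steps (10 → 23 through steps 5–11; equally 1 → 23 through steps 1–4 and 9–11).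

Steps most likely to fail:

1. Step 11 (proposed new method). The ring-opened enolate may be protonated by the imidazole that forms, or by adventitious water, before it is C-acylated. Re-enolisation could then occur on the wrong side, with proton exchange at the α-oxy carbon and loss of enantiopurity, or enolate and acyl imidazole could react between molecules. Fallback with known chemistry, setting out from 20 and returning at 23: 20 would be opened by base-catalysed methanolysis (MeOH, cat. K2CO3, 0 °C), the known alcoholysis of alkylidene cyclic carbonates at the enol C–O bond, to methyl (4S,6E,10E)-13-[5-(furan-3-ylmethyl)furan-3-yl]-6,10-dimethyl-3-oxotrideca-6,10-dien-4-yl carbonate F1. F1 would then be closed by a carbonate Claisen (Dieckmann-type) condensation of the kinetic ethyl-ketone enolate (LiN(SiMe3)2, 2.2 equiv, THF, −78 °C; then cold dilute HCl) to give 23.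

2. Step 7. Propynyl transfer to the allylpalladium may outrun CO insertion (direct allyl–alkynyl coupling), the allylpalladium may scramble the 6E geometry by π–σ–π isomerisation, or the skipped ynone may drift into conjugation. Fallback setting out from 13 and returning at 15, which separates CO uptake from alkynyl delivery: 13 would be hydroxycarbonylated (CO, H2O, PdCl2(PPh3)2, NaOAc, THF) to (3E,7E)-9-acetoxy-3,7-dimethylnona-3,7-dienoic acid F2. F2 would be converted with oxalyl chloride and catalytic DMF (CH2Cl2, 0 °C) into (2E,6E)-9-chloro-3,7-dimethyl-9-oxonona-2,6-dien-1-yl acetate F3, and F3 coupled with stannane 14 without CO (Stille acylation, Pd2(dba)3/PPh3, THF, 25 °C) to give 15.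

3. Step 10. A secondary carbinol with an internal alkyne may cyclise slowly, and DBU may shift the exocyclic double bond into the ring (prototropic isomerisation to the vinylene carbonate), which would erase the stereocenter. Fallback setting out from 19 and returning at 20, with no base and no CO2 in the cyclisation: 19 would be acylated (Boc2O, cat. DMAP, CH2Cl2, 0 °C) to tert-butyl (4S,6E,10E)-13-[5-(furan-3-ylmethyl)furan-3-yl]-6,10-dimethyltrideca-6,10-dien-2-yn-4-yl carbonate F4. F4 would be cyclised with (Ph3P)AuNTf2 (2 mol%, CH2Cl2, 25 °C), the gold-catalysed 5-exo closure of propargylic tert-butyl carbonates with loss of isobutene, to give 20.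

**Further compounds**

F1 | step 11 | methyl (4S,6E,10E)-13-[5-(furan-3-ylmethyl)furan-3-yl]-6,10-dimethyl-3-oxotrideca-6,10-dien-4-yl carbonate | CCC(=O)[C@H](C/C(C)=C/CC/C(C)=C/CCc1coc(Cc2ccoc2)c1)OC(=O)OC
F2 | step 7 | (3E,7E)-9-acetoxy-3,7-dimethylnona-3,7-dienoic acid | OC(=O)C/C(C)=C/CC/C(C)=C/COC(C)=O
F3 | step 7 | (2E,6E)-9-chloro-3,7-dimethyl-9-oxonona-2,6-dien-1-yl acetate | ClC(=O)C/C(C)=C/CC/C(C)=C/COC(C)=O
F4 | step 10 | tert-butyl (4S,6E,10E)-13-[5-(furan-3-ylmethyl)furan-3-yl]-6,10-dimethyltrideca-6,10-dien-2-yn-4-yl carbonate | CC#C[C@H](C/C(C)=C/CC/C(C)=C/CCc1coc(Cc2ccoc2)c1)OC(=O)OC(C)(C)C
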